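The route cuts the pyranone (ring C) at C4–C3 and O1–C2. Ring A carries the C4 carbonyl on C4a and O1 on the adjacent C8a, which is the pattern of a salicylaldehyde. C2=C3 with its C3 aryl group maps onto an arylalkyne. A rhodium-catalysed, copper-reoxidised annulation through the formyl C–H bond forms both bonds and ring C in one operation. The precursors are 2-hydroxy-3-methoxy-4,6-bis(methoxymethoxy)benzaldehyde, with only one free ortho OH, and the (2,4,5-trimethoxyphenyl)(trimethylsilyl)alkyne, whose silicon holds the place of H-2. Desilylation, acetal removal and a C8-blocked aromatic Claisen shift from O7 then place the prenyl group at C6.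

Key step: step 8

Remark: the target has no stereocentre and no stereogenic double bond (the prenyl alkene ends in two methyl groups). It is therefore achiral and the route needs no stereocontrol. Chromone numbering (O1 to C8a) is used for ring positions.

Step 1
Reactants: 1 2,4,6-trihydroxybenzaldehyde
Product: 2 2-hydroxy-4,6-bis(methoxymethoxy)benzaldehyde
Conditions: MOMCl (2.2 equiv), i-Pr2NEt (2.5 equiv), CH2Cl2, 0 °C to rt
Reagents that add atoms: chloromethyl methyl ether, COCCl
Why: Williamson-type O-alkylation in which the 4-OH and one ortho OH react, while the last ortho OH is held in a hydrogen bond to the formyl oxygen and stays free when only two equivalents of reagent are used.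

Step 2
Reactants: 2 2-hydroxy-4,6-bis(methoxymethoxy)benzaldehyde
Product: 3 2-(benzyloxy)-4,6-bis(methoxymethoxy)benzaldehyde
Conditions: BnBr (1.2 equiv), K2CO3, DMF, 60 °C
Reagents that add atoms: benzyl bromide, BrCc1ccccc1
Why: Williamson etherification in warm DMF overcomes the chelated phenol and gives a mask orthogonal to the MOM acetals, which marks the oxygen that later becomes O1.

Step 3
Reactants: 3 2-(benzyloxy)-4,6-bis(methoxymethoxy)benzaldehyde
Product: 5 2-(benzyloxy)-4,6-bis(methoxymethoxy)phenol, via aryl formate 4 (not isolated)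
Conditions: mCPBA (1.3 equiv), CH2Cl2, 0 °C to rt; aq. Na2S2O3/NaHCO3 wash; then K2CO3 (cat.), MeOH, rt
Reagents that add atoms: 3-chloroperoxybenzoic acid, O=C(OO)c1cccc(Cl)c1
Why: Baeyer–Villiger (Dakin-type) oxidation in which the very electron-rich trialkoxyaryl group migrates to give formate 4, which base-catalysed methanolysis cleaves without touching the benzyl or MOM ethers.

Step 4
Reactants: 5 2-(benzyloxy)-4,6-bis(methoxymethoxy)phenol
Product: 6 1-(benzyloxy)-2-methoxy-3,5-bis(methoxymethoxy)benzene
Conditions: MeI (1.5 equiv), K2CO3, DMF, rt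
Reagents that add atoms: iodomethane, CI
Why: Williamson methylation of the only free phenol installs the future C8 methoxy group.

Step 5
Reactants: 6 1-(benzyloxy)-2-methoxy-3,5-bis(methoxymethoxy)benzene
Product: 7 2-methoxy-3,5-bis(methoxymethoxy)phenol
Conditions: H2 (1 atm), 10% Pd/C, EtOAc–EtOH, rt
Reagents that add atoms: none
Why: Catalytic hydrogenolysis cleaves only the benzylic C–O bond, since aryl MOM acetals and the methyl ether are inert under these neutral conditions.

Step 6
Reactants: 7 2-methoxy-3,5-bis(methoxymethoxy)phenol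
Product: 8 2-hydroxy-3-methoxy-4,6-bis(methoxymethoxy)benzaldehyde
Conditions: MgCl2 (anhydrous), Et3N, (CH2O)n, MeCN, 80 °C; cold dilute HCl work-up
Reagents that add atoms: paraformaldehyde (reacts as formaldehyde), C=O
Why: Casnati–Skattebøl magnesium-mediated ortho-formylation delivers formaldehyde within the magnesium phenoxide chelate to the only free ortho carbon (the other bears OMe), and a second formaldehyde accepts hydride to set the aldehyde level, so the position between the two OMOM groups is left alone.

Step 7
Reactants: 9 1-bromo-2,4,5-trimethoxybenzene; 10 ethynyltrimethylsilane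
Product: 11 trimethyl[(2,4,5-trimethoxyphenyl)ethynyl]silane
Conditions: Pd(PhCN)2Cl2 (3 mol %), t-Bu3P·HBF4 (6 mol %), CuI (2 mol %), i-Pr2NH, dioxane, rt to 45 °C
Reagents that add atoms: none
Why: Sonogashira coupling in which the bulky electron-rich phosphine speeds oxidative addition into the electron-rich aryl bromide at low temperature, so volatile 10 is retained and the C–Si bond survives.

Step 8
Reactants: 8 2-hydroxy-3-methoxy-4,6-bis(methoxymethoxy)benzaldehyde; 11 trimethyl[(2,4,5-trimethoxyphenyl)ethynyl]silane
Product: 12 8-methoxy-5,7-bis(methoxymethoxy)-2-(trimethylsilyl)-3-(2,4,5-trimethoxyphenyl)-4H-chromen-4-one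
Conditions: [RhCl(cod)]2 (2.5 mol %), 1,2,3,4-tetraphenylcyclopenta-1,3-diene (10 mol %), Cu(OAc)2 (anhydrous, 2.2 equiv), 4 Å MS, 11 (1.5 equiv), o-xylene, 130 °C, N2
Reagents that add atoms: none
Why: The acetate-bearing cyclopentadienyl-Rh(III) species formed in situ binds the phenoxide of 8 and cleaves the formyl C–H bond (concerted metalation–deprotonation) to give a five-membered acyl rhodacycle, 11 inserts syn into the Rh–acyl bond to give a seven-membered rhodacycle, and C(sp2)–O reductive elimination releases 12 while two Cu(II) acetates reoxidise Rh(I). The closest known reaction type is the rhodium/copper oxidative coupling of salicylaldehydes with internal alkynes to 2,3-disubstituted chromones, applied here to an aryl(silyl)alkyne. The single new ring, the six-membered pyranone, closes as a formal [4+2] of O1–C8a–C4a–C4 with the two alkyne carbons: C4–C3 arises in the insertion and O1–C2 in the ring-contracting reductive elimination. No stereocentre is created. The step needs one insertion orientation, and the silyl group secures it because silicon prefers the carbon that becomes bound to the metal (stabilised α-silyl metal–carbon bond, long C–Si bond next to the crowded rhodium), as in Larock-type annulations of silylalkynes, so the acyl carbon adds to the aryl-bearing carbon and silicon ends at C2. It also needs O1 to come from the oxygen next to the methoxy group, which the MOM cap on the other ortho oxygen secures; anhydrous oxidant, sieves and nitrogen are chosen to hold back alkyne desilylation with oxidative dimerisation and acetal loss.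

Step 9
Reactants: 12 8-methoxy-5,7-bis(methoxymethoxy)-2-(trimethylsilyl)-3-(2,4,5-trimethoxyphenyl)-4H-chromen-4-one
Product: 13 8-methoxy-5,7-bis(methoxymethoxy)-3-(2,4,5-trimethoxyphenyl)-4H-chromen-4-one
Conditions: TBAF (1.2 equiv), AcOH (1.2 equiv), THF, 0 °C to rt
Reagents that add atoms: none
Why: Fluoride-induced protodesilylation, in which fluoride adds to silicon and acetic acid protonates the C2(sp2)–Si bond next to O1, while the buffer keeps the medium from opening the base-sensitive pyranone and the MOM groups are unaffected.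

Step 10
Reactants: 13 8-methoxy-5,7-bis(methoxymethoxy)-3-(2,4,5-trimethoxyphenyl)-4H-chromen-4-one
Product: 14 isocaviunin, 5,7-dihydroxy-8-methoxy-3-(2,4,5-trimethoxyphenyl)-4H-chromen-4-one
Conditions: HCl (1.25 M in MeOH), 45 °C
Reagents that add atoms: none
Why: Acid-catalysed acetal exchange with methanol removes both MOM groups before any acid-sensitive prenyl unit is present, and the aryl methyl ethers and the pyranone are stable to dilute methanolic HCl.

Step 11
Reactants: 15 2-methylbut-3-en-2-ol
Product: 16 tert-butyl 2-methylbut-3-en-2-yl carbonate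
Conditions: n-BuLi (1.05 equiv), THF, −78 to 0 °C; Boc2O (1.1 equiv), 0 °C to rt; water quench
Reagents that add atoms: di-tert-butyl dicarbonate, CC(C)(C)OC(=O)OC(=O)OC(C)(C)C
Why: Carbonate formation by O-acylation, where deprotonation with n-BuLi makes the hindered tertiary allylic alcohol reactive towards Boc2O without ionising it.

Step 12
Reactants: 14 isocaviunin; 16 tert-butyl 2-methylbut-3-en-2-yl carbonate
Product: 17 5-hydroxy-8-methoxy-7-[(2-methylbut-3-en-2-yl)oxy]-3-(2,4,5-trimethoxyphenyl)-4H-chromen-4-one
Conditions: 16 (1.3 equiv), Pd(PPh3)4 (5 mol %), THF, 0 °C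
Reagents that add atoms: none
Why: Tsuji–Trost O-allylation, in which decarboxylative ionisation of 16 gives a 1,1-dimethyl-π-allylpalladium tert-butoxide pair, the base deprotonates the more acidic unchelated 7-OH, and the phenoxide attacks the more substituted allyl terminus under kinetic control at low temperature while the 5-OH stays hydrogen-bonded to C4=O.

Step 13
Reactants: 17 5-hydroxy-8-methoxy-7-[(2-methylbut-3-en-2-yl)oxy]-3-(2,4,5-trimethoxyphenyl)-4H-chromen-4-one
Product: 19 6-prenylisocaviunin [5,7-dihydroxy-8-methoxy-6-(3-methylbut-2-en-1-yl)-3-(2,4,5-trimethoxyphenyl)-4H-chromen-4-one], via cyclohexadienone 18 (not isolated)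
Conditions: PhNEt2, 130 °C, N2
Reagents that add atoms: none
Why: Aromatic Claisen rearrangement, a [3,3] shift from O7 that inverts the allyl unit so the tertiary ether delivers a linear prenyl group; only the C6 adduct 18 can rearomatise because C8 bears OMe, and the transient C6 stereocentre of 18 vanishes on enolisation.

Compound list
1 | 2,4,6-trihydroxybenzaldehyde | O=Cc1c(O)cc(O)cc1O | starting material
2 | 2-hydroxy-4,6-bis(methoxymethoxy)benzaldehyde | O=Cc1c(O)cc(OCOC)cc1OCOC | intermediate
3 | 2-(benzyloxy)-4,6-bis(methoxymethoxy)benzaldehyde | O=Cc1c(OCc2ccccc2)cc(OCOC)cc1OCOC | intermediate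
4 | 2-(benzyloxy)-4,6-bis(methoxymethoxy)phenyl formate (not isolated) | O=COc1c(OCc2ccccc2)cc(OCOC)cc1OCOC | intermediate
5 | 2-(benzyloxy)-4,6-bis(methoxymethoxy)phenol | Oc1c(OCc2ccccc2)cc(OCOC)cc1OCOC | intermediate
6 | 1-(benzyloxy)-2-methoxy-3,5-bis(methoxymethoxy)benzene | COc1c(OCc2ccccc2)cc(OCOC)cc1OCOC | intermediate
7 | 2-methoxy-3,5-bis(methoxymethoxy)phenol | COc1c(O)cc(OCOC)cc1OCOC | intermediate
8 | 2-hydroxy-3-methoxy-4,6-bis(methoxymethoxy)benzaldehyde | O=Cc1c(O)c(OC)c(OCOC)cc1OCOC | intermediate
9 | 1-bromo-2,4,5-trimethoxybenzene | COc1cc(OC)c(Br)cc1OC | starting material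
10 | ethynyltrimethylsilane | C#C[Si](C)(C)C | starting material
11 | trimethyl[(2,4,5-trimethoxyphenyl)ethynyl]silane | COc1cc(OC)c(C#C[Si](C)(C)C)cc1OC | intermediate
12 | 8-methoxy-5,7-bis(methoxymethoxy)-2-(trimethylsilyl)-3-(2,4,5-trimethoxyphenyl)-4H-chromen-4-one | O=c1c(-c2cc(OC)c(OC)cc2OC)c([Si](C)(C)C)oc2c(OC)c(OCOC)cc(OCOC)c12 | intermediate
13 | 8-methoxy-5,7-bis(methoxymethoxy)-3-(2,4,5-trimethoxyphenyl)-4H-chromen-4-one | O=c1c(-c2cc(OC)c(OC)cc2OC)coc2c(OC)c(OCOC)cc(OCOC)c12 | intermediate
14 | isocaviunin, 5,7-dihydroxy-8-methoxy-3-(2,4,5-trimethoxyphenyl)-4H-chromen-4-one | O=c1c(-c2cc(OC)c(OC)cc2OC)coc2c(OC)c(O)cc(O)c12 | intermediate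
15 | 2-methylbut-3-en-2-ol | C=CC(C)(C)O | starting material
16 | tert-butyl 2-methylbut-3-en-2-yl carbonate | C=CC(C)(C)OC(=O)OC(C)(C)C | intermediate
17 | 5-hydroxy-8-methoxy-7-[(2-methylbut-3-en-2-yl)oxy]-3-(2,4,5-trimethoxyphenyl)-4H-chromen-4-one | O=c1c(-c2cc(OC)c(OC)cc2OC)coc2c(OC)c(OC(C)(C)C=C)cc(O)c12 | intermediate
18 | 5-hydroxy-8-methoxy-6-(3-methylbut-2-en-1-yl)-3-(2,4,5-trimethoxyphenyl)-6H-chromene-4,7-dione (not isolated, racemic at C6) | COc1cc(OC)c(cc1OC)C1=COC2=C(OC)C(=O)C(CC=C(C)C)C(O)=C2C1=O | intermediate
19 | 6-prenylisocaviunin, 5,7-dihydroxy-8-methoxy-6-(3-methylbut-2-en-1-yl)-3-(2,4,5-trimethoxyphenyl)-4H-chromen-4-one (achiral) | COc1cc(OC)c(-c2coc3c(OC)c(O)c(CC=C(C)C)c(O)c3c2=O)cc1OC | target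

Total step count: 13. Longest linear sequence: 11 (steps 1–6, 8–10, 12, 13).

Steps most likely to fail

1. Step 8.
- **What may go wrong:** The alkyne may insert in the reverse sense. Silicon may be lost from the alkyne before insertion, followed by copper-mediated oxidative dimerisation. The acyl-rhodium species may decarbonylate. The MOM group ortho to the aldehyde may be lost, which would blur the choice of O1. Loss of silicon after ring closure is harmless, because it leads to 13.
- **Fallback:** Ring C is built by the enaminone, 3-iodochromone and cross-coupling sequence, setting out from 8.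
  - Addition of MeMgBr (excess, THF, 0 °C) should give the racemic benzylic alcohol 2-(1-hydroxyethyl)-6-methoxy-3,5-bis(methoxymethoxy)phenol F1.
  - MnO2 in CH2Cl2 oxidises it to 1-[2-hydroxy-3-methoxy-4,6-bis(methoxymethoxy)phenyl]ethan-1-one F2.
  - DMF dimethyl acetal at 90 °C condenses it to (E)-3-(dimethylamino)-1-[2-hydroxy-3-methoxy-4,6-bis(methoxymethoxy)phenyl]prop-2-en-1-one F3.
  - Iodine in MeOH at rt closes and iodinates this to 3-iodo-8-methoxy-5,7-bis(methoxymethoxy)-4H-chromen-4-one F4.
  - Suzuki–Miyaura coupling with commercial 2,4,5-trimethoxyphenylboronic acid (Pd(dppf)Cl2, Na2CO3, DME–H2O, 80 °C) comes back to the route at 13.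

2. Step 12.
- **What may go wrong:** The phenoxide may attack the unsubstituted allyl terminus. Palladium may re-ionise the branched ether and drift it to the linear ether. The chelated 5-OH may undergo a second alkylation.
- **Fallback:** The fallback avoids π-allyl chemistry and sets out from 14. Copper-catalysed O-alkylation with commercial 3-chloro-3-methylbut-1-yne (DBU, CuCl2·2H2O cat., MeCN, 0 °C) should give 5-hydroxy-8-methoxy-7-[(2-methylbut-3-yn-2-yl)oxy]-3-(2,4,5-trimethoxyphenyl)-4H-chromen-4-one F5. Lindlar semihydrogenation (H2, Pd/CaCO3–Pb, quinoline, EtOAc, rt) comes back to the route at 17.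

3. Step 13.
- **What may go wrong:** The tertiary allyl ether may ionise or eliminate with loss of the C5 unit before the sigmatropic shift. Trace acid may cyclise the new prenyl group onto a neighbouring phenol.
- **Fallback:** The fallback gives up the O-to-C transfer and sets out from 14. Nuclear C-prenylation of the ambident phenoxide with prenyl bromide (KOH, MeOH, 0 °C to rt) can only occur at C6, because C8 is blocked. Material that reacts at oxygen is removed by chromatography. This comes back to the route directly at 19 and makes no new compound (F0).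

Further compounds
F1 | step 8 | 2-(1-hydroxyethyl)-6-methoxy-3,5-bis(methoxymethoxy)phenol (racemic) | CC(O)c1c(O)c(OC)c(OCOC)cc1OCOC
F2 | step 8 | 1-[2-hydroxy-3-methoxy-4,6-bis(methoxymethoxy)phenyl]ethan-1-one | CC(=O)c1c(O)c(OC)c(OCOC)cc1OCOC
F3 | step 8 | (E)-3-(dimethylamino)-1-[2-hydroxy-3-methoxy-4,6-bis(methoxymethoxy)phenyl]prop-2-en-1-one | CN(C)/C=C/C(=O)c1c(O)c(OC)c(OCOC)cc1OCOC
F4 | step 8 | 3-iodo-8-methoxy-5,7-bis(methoxymethoxy)-4H-chromen-4-one | O=c1c(I)coc2c(OC)c(OCOC)cc(OCOC)c12
F5 | step 12 | 5-hydroxy-8-methoxy-7-[(2-methylbut-3-yn-2-yl)oxy]-3-(2,4,5-trimethoxyphenyl)-4H-chromen-4-one | O=c1c(-c2cc(OC)c(OC)cc2OC)coc2c(OC)c(OC(C)(C)C#C)cc(O)c12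
F0 | step 13 | none | none
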